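The dihydrofuran ring is cut at C3–C3a and O1–C7a. Because the benzene ring carries oxygen at C4, C6 and C7a in a 1,3,5-pattern, it maps onto threefold-symmetric 1,3,5-trifluorobenzene, whose every C–H is flanked by two fluorines. In one operation its aryllithium opens an (S)-epoxide at CH2 (C3a–C3) and the liberated C2 alkoxide displaces either equivalent ortho fluorine (C7a–O1), closing ring O1–C2–C3–C3a–C7a with C2 untouched. The precursor is (S)-2-(oxiran-2-yl)propan-2-ol as its methoxymethyl ether; an acetal is chosen over a silyl ether because a silyl group could migrate to the neighbouring alkoxide and divert closure to a chroman. The two remaining fluorines then steer C5 and C7 metalation and are exchanged for oxygen.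

Key step: step 4

Remark: the sense of the kinetic resolution in step 3 is assigned by analogy with other terminal epoxides, for which the (R,R)-catalyst consumes the enantiomer that carries the (R) descriptor here; the configuration of 4 is to be confirmed before use, and the (S,S)-catalyst would serve if the sense were opposite.

Step 1
Reactants: 1 2-methylbut-3-en-2-ol
Product: 2 3-(methoxymethoxy)-3-methylbut-1-ene
Conditions: MOMCl, i-Pr2NEt, NaI (cat.), CH2Cl2, 0 to 40 °C
Reagents that add atoms: chloromethyl methyl ether (MOMCl), COCCl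
Why: O-alkylation of the tertiary alcohol with the α-chloro ether under amine base (methoxymethyl ether formation) gives an acetal that cannot migrate to a neighbouring alkoxide later; no stereocentre is formed.

Step 2
Reactants: 2 3-(methoxymethoxy)-3-methylbut-1-ene
Product: 3 rac-2-[2-(methoxymethoxy)propan-2-yl]oxirane
Conditions: mCPBA, NaHCO3, CH2Cl2, rt to 40 °C
Reagents that add atoms: 3-chloroperoxybenzoic acid (mCPBA), O=C(OO)c1cccc(Cl)c1
Why: Prilezhaev epoxidation of the monosubstituted alkene by the peracid, buffered so that the acetal and the new epoxide survive, gives the racemate.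

Step 3
Reactants: 3 rac-2-[2-(methoxymethoxy)propan-2-yl]oxirane
Product: 4 (2S)-2-[2-(methoxymethoxy)propan-2-yl]oxirane
Conditions: (R,R)-(salen)Co(OAc) (2 mol%; salen = N,N'-bis(3,5-di-tert-butylsalicylidene)cyclohexane-1,2-diaminate; trivalent cobalt, made from the divalent cobalt complex (R,R)-(salen)Co with AcOH in air), H2O (0.55 equiv), THF (minimal), 0 °C to rt; distillation
Reagents that add atoms: none
Why: Hydrolytic kinetic resolution of a terminal epoxide (Jacobsen): the (R,R)-catalyst should hydrolyse the (R)-epoxide at CH2 much faster, so the unreacted (S)-epoxide, whose C2 becomes the only stereocentre of the target, is recovered enantioenriched by distillation from the diol.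

Step 4
Reactants: 5 1,3,5-trifluorobenzene; 4 (2S)-2-[2-(methoxymethoxy)propan-2-yl]oxirane
Product: 8 (2S)-4,6-difluoro-2-[2-(methoxymethoxy)propan-2-yl]-2,3-dihydro-1-benzofuran, via 2,4,6-trifluorophenyllithium 6 (not isolated), via ring-opened alcohol 7 (not isolated)
Conditions: 5, n-BuLi, THF, −78 °C; 4 then BF3·OEt2, −78 °C; H2O quench, organic phase dried and switched to DMF; KOtBu, DMF, 0 to 60 °C
Reagents that add atoms: none
Why: Deprotonation of 5 at a C–H flanked by two fluorines gives aryllithium 6, which attacks the BF3-activated epoxide 4 in an SN2 opening at the unhindered CH2 to form C3a–C3, and after the water quench the secondary potassium alkoxide of 7 adds to an ortho C–F carbon and expels fluoride through a Meisenheimer anion to form C7a–O1. The closest known reactions are the BF3-assisted opening of epoxides by ortho-fluoroaryllithiums and the base-mediated cyclisation of 2-(2-fluoroaryl)ethanols to dihydrobenzofurans. The dihydrofuran ring closes in a 5-exo addition–elimination (intramolecular SNAr) that the two remaining meta fluorines accelerate. No stereocentre is created: C2 comes from 4 and none of its bonds is broken, so it should stay (S). The step needs attack at the terminal epoxide carbon before 6 loses LiF to an aryne, which the Lewis acid at −78 °C secures, and a single direction of ring fusion, which the equivalence of the two ortho fluorines guarantees. The tertiary oxygen is held as a methoxymethyl acetal that cannot migrate, so only the C2 alkoxide can reach the ring and a 6-exo closure to a chroman is excluded.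

Step 5
Reactants: 8 (2S)-4,6-difluoro-2-[2-(methoxymethoxy)propan-2-yl]-2,3-dihydro-1-benzofuran; 9 1-bromo-3-methylbut-2-ene
Product: 12 (2S)-4,6-difluoro-2-[2-(methoxymethoxy)propan-2-yl]-5-(3-methylbut-2-en-1-yl)-2,3-dihydro-1-benzofuran, via C5 aryllithium 10 (not isolated), via C5 arylcopper 11 (not isolated)
Conditions: n-BuLi, THF, −78 °C; CuBr·SMe2, −78 °C; 9, −78 °C to rt
Reagents that add atoms: none
Why: Directed ortho-lithiation takes place at C5, the only C–H between two fluorines and therefore the most acidic, and the arylcopper made by transmetalation should substitute prenyl bromide at its primary carbon (copper-mediated allylic alkylation) to give the linear prenyl group.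

Step 6
Reactants: 13 3-(4-methoxyphenyl)propanoic acid
Product: 15 N-methoxy-3-(4-methoxyphenyl)-N-methylpropanamide, via acyl imidazolide 14 (not isolated)
Conditions: CDI, CH2Cl2, rt; MeNH(OMe)·HCl, rt
Reagents that add atoms: N,O-dimethylhydroxylamine hydrochloride, CNOC.Cl
Why: Amide formation through the acyl imidazolide (CDI coupling) is a standard way to the Weinreb amide.

Step 7
Reactants: 12 (2S)-4,6-difluoro-2-[2-(methoxymethoxy)propan-2-yl]-5-(3-methylbut-2-en-1-yl)-2,3-dihydro-1-benzofuran; 15 N-methoxy-3-(4-methoxyphenyl)-N-methylpropanamide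
Product: 18 1-[(2S)-4,6-difluoro-2-[2-(methoxymethoxy)propan-2-yl]-5-(3-methylbut-2-en-1-yl)-2,3-dihydro-1-benzofuran-7-yl]-3-(4-methoxyphenyl)propan-1-one, via C7 aryllithium 16 (not isolated), via tetrahedral lithium adduct 17 (not isolated)
Conditions: n-BuLi, THF, −78 °C; 15, −78 to −50 °C; H2O quench
Reagents that add atoms: none
Why: With C5 blocked, directed ortho-lithiation removes the remaining ring hydrogen at C7 between F and O1, and the aryllithium adds once to the Weinreb amide because the chelated tetrahedral adduct 17 survives until the quench (Weinreb ketone synthesis).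

Step 8
Reactants: 18 1-[(2S)-4,6-difluoro-2-[2-(methoxymethoxy)propan-2-yl]-5-(3-methylbut-2-en-1-yl)-2,3-dihydro-1-benzofuran-7-yl]-3-(4-methoxyphenyl)propan-1-one
Product: 20 1-[(2S)-4,6-bis(allyloxy)-2-[2-(methoxymethoxy)propan-2-yl]-5-(3-methylbut-2-en-1-yl)-2,3-dihydro-1-benzofuran-7-yl]-3-(4-methoxyphenyl)propan-1-one, via monoallyl ether 19 (not isolated)
Conditions: NaH, allyl alcohol (solvent), 95 °C
Reagents that add atoms: allyl alcohol (used as sodium allyloxide), C=CCO
Why: Twofold nucleophilic aromatic substitution (SNAr): the C7 ketone lies ortho to C6–F and para to C4–F and stabilises both Meisenheimer anions, each new alkoxy group is meta to the remaining fluorine, and the alcohol solvent keeps the ketone from resting as its unreactive enolate.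

Step 9
Reactants: 20 1-[(2S)-4,6-bis(allyloxy)-2-[2-(methoxymethoxy)propan-2-yl]-5-(3-methylbut-2-en-1-yl)-2,3-dihydro-1-benzofuran-7-yl]-3-(4-methoxyphenyl)propan-1-one
Product: 21 1-[(2S)-4,6-bis(allyloxy)-2-(2-hydroxypropan-2-yl)-5-(3-methylbut-2-en-1-yl)-2,3-dihydro-1-benzofuran-7-yl]-3-(4-methoxyphenyl)propan-1-one
Conditions: conc. HCl (cat.), MeOH, 45 °C
Reagents that add atoms: none
Why: Acid-catalysed transacetalisation to methanol removes the methoxymethyl group while both phenols are still allyl-capped, so no free ortho-hydroxyl can add to the prenyl alkene under acid.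

Step 10
Reactants: 21 1-[(2S)-4,6-bis(allyloxy)-2-(2-hydroxypropan-2-yl)-5-(3-methylbut-2-en-1-yl)-2,3-dihydro-1-benzofuran-7-yl]-3-(4-methoxyphenyl)propan-1-one
Product: 23 1-[(2S)-4,6-dihydroxy-2-(2-hydroxypropan-2-yl)-5-(3-methylbut-2-en-1-yl)-2,3-dihydro-1-benzofuran-7-yl]-3-(4-methoxyphenyl)propan-1-one (CNP0150199.1), via monoallyl phenol 22 (not isolated)
Conditions: Pd(PPh3)4 (5 mol%), morpholine, THF, rt
Reagents that add atoms: none
Why: Tsuji–Trost-type deallylation: zerovalent palladium ionises each aryl allyl ether to a π-allyl complex that morpholine captures, which frees both phenols under near-neutral conditions and leaves the prenyl alkene, the ketone, the tertiary alcohol and C2 untouched.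

Compound list
1 | 2-methylbut-3-en-2-ol | CC(C)(O)C=C | starting material
2 | 3-(methoxymethoxy)-3-methylbut-1-ene | COCOC(C)(C)C=C | intermediate
3 | rac-2-[2-(methoxymethoxy)propan-2-yl]oxirane | COCOC(C)(C)C1CO1 | intermediate
4 | (2S)-2-[2-(methoxymethoxy)propan-2-yl]oxirane | COCOC(C)(C)[C@@H]1CO1 | intermediate
5 | 1,3,5-trifluorobenzene | Fc1cc(F)cc(F)c1 | starting material
6 | 2,4,6-trifluorophenyllithium (formed in situ) | [Li]c1c(F)cc(F)cc1F | intermediate
7 | (2S)-3-(methoxymethoxy)-3-methyl-1-(2,4,6-trifluorophenyl)butan-2-ol (carried on in solution) | COCOC(C)(C)[C@@H](O)Cc1c(F)cc(F)cc1F | intermediate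
8 | (2S)-4,6-difluoro-2-[2-(methoxymethoxy)propan-2-yl]-2,3-dihydro-1-benzofuran | COCOC(C)(C)[C@@H]1Cc2c(F)cc(F)cc2O1 | intermediate
9 | 1-bromo-3-methylbut-2-ene | CC(C)=CCBr | starting material
10 | [(2S)-4,6-difluoro-2-[2-(methoxymethoxy)propan-2-yl]-2,3-dihydro-1-benzofuran-5-yl]lithium (formed in situ) | COCOC(C)(C)[C@@H]1Cc2c(F)c([Li])c(F)cc2O1 | intermediate
11 | [(2S)-4,6-difluoro-2-[2-(methoxymethoxy)propan-2-yl]-2,3-dihydro-1-benzofuran-5-yl]copper (formed in situ) | COCOC(C)(C)[C@@H]1Cc2c(F)c([Cu])c(F)cc2O1 | intermediate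
12 | (2S)-4,6-difluoro-2-[2-(methoxymethoxy)propan-2-yl]-5-(3-methylbut-2-en-1-yl)-2,3-dihydro-1-benzofuran | COCOC(C)(C)[C@@H]1Cc2c(F)c(CC=C(C)C)c(F)cc2O1 | intermediate
13 | 3-(4-methoxyphenyl)propanoic acid | COc1ccc(CCC(=O)O)cc1 | starting material
14 | 1-(imidazol-1-yl)-3-(4-methoxyphenyl)propan-1-one (formed in situ) | COc1ccc(CCC(=O)n2ccnc2)cc1 | intermediate
15 | N-methoxy-3-(4-methoxyphenyl)-N-methylpropanamide | COc1ccc(CCC(=O)N(C)OC)cc1 | intermediate
16 | [(2S)-4,6-difluoro-2-[2-(methoxymethoxy)propan-2-yl]-5-(3-methylbut-2-en-1-yl)-2,3-dihydro-1-benzofuran-7-yl]lithium (formed in situ) | COCOC(C)(C)[C@@H]1Cc2c(F)c(CC=C(C)C)c(F)c([Li])c2O1 | intermediate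
17 | lithium 1-[(2S)-4,6-difluoro-2-[2-(methoxymethoxy)propan-2-yl]-5-(3-methylbut-2-en-1-yl)-2,3-dihydro-1-benzofuran-7-yl]-1-[methoxy(methyl)amino]-3-(4-methoxyphenyl)propan-1-olate (formed in situ; epimers at the aminal carbon) | COc1ccc(CCC(O[Li])(N(C)OC)c2c(F)c(CC=C(C)C)c(F)c3c2O[C@H](C(C)(C)OCOC)C3)cc1 | intermediate
18 | 1-[(2S)-4,6-difluoro-2-[2-(methoxymethoxy)propan-2-yl]-5-(3-methylbut-2-en-1-yl)-2,3-dihydro-1-benzofuran-7-yl]-3-(4-methoxyphenyl)propan-1-one | COc1ccc(CCC(=O)c2c(F)c(CC=C(C)C)c(F)c3c2O[C@H](C(C)(C)OCOC)C3)cc1 | intermediate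
19 | 1-[(2S)-4-(allyloxy)-6-fluoro-2-[2-(methoxymethoxy)propan-2-yl]-5-(3-methylbut-2-en-1-yl)-2,3-dihydro-1-benzofuran-7-yl]-3-(4-methoxyphenyl)propan-1-one (formed in situ; drawn as the para-substituted isomer, the 6-allyloxy-4-fluoro isomer would converge on 20) | COc1ccc(CCC(=O)c2c(F)c(CC=C(C)C)c(OCC=C)c3c2O[C@H](C(C)(C)OCOC)C3)cc1 | intermediate
20 | 1-[(2S)-4,6-bis(allyloxy)-2-[2-(methoxymethoxy)propan-2-yl]-5-(3-methylbut-2-en-1-yl)-2,3-dihydro-1-benzofuran-7-yl]-3-(4-methoxyphenyl)propan-1-one | COc1ccc(CCC(=O)c2c(OCC=C)c(CC=C(C)C)c(OCC=C)c3c2O[C@H](C(C)(C)OCOC)C3)cc1 | intermediate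
21 | 1-[(2S)-4,6-bis(allyloxy)-2-(2-hydroxypropan-2-yl)-5-(3-methylbut-2-en-1-yl)-2,3-dihydro-1-benzofuran-7-yl]-3-(4-methoxyphenyl)propan-1-one | COc1ccc(CCC(=O)c2c(OCC=C)c(CC=C(C)C)c(OCC=C)c3c2O[C@H](C(C)(C)O)C3)cc1 | intermediate
22 | 1-[(2S)-6-(allyloxy)-4-hydroxy-2-(2-hydroxypropan-2-yl)-5-(3-methylbut-2-en-1-yl)-2,3-dihydro-1-benzofuran-7-yl]-3-(4-methoxyphenyl)propan-1-one (formed in situ; drawn with the C4 ether cleaved first, the other order would converge on 23) | COc1ccc(CCC(=O)c2c(OCC=C)c(CC=C(C)C)c(O)c3c2O[C@H](C(C)(C)O)C3)cc1 | intermediate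
23 | 1-[(2S)-4,6-dihydroxy-2-(2-hydroxypropan-2-yl)-5-(3-methylbut-2-en-1-yl)-2,3-dihydro-1-benzofuran-7-yl]-3-(4-methoxyphenyl)propan-1-one (CNP0150199.1) | COc1ccc(CCC(=O)c2c(O)c(CC=C(C)C)c(O)c3c2O[C@H](C(C)(C)O)C3)cc1 | target

Total step count: 10. Longest linear sequence: 9 steps (steps 1–5 and 7–10; step 6 is a one-step side branch).

Steps most likely to fail

Step 4. The fluorine-stabilised aryllithium may lose lithium fluoride to an aryne before it alkylates. The Lewis acid may also be tied up by the acetal oxygens, so that the epoxide opens slowly or rearranges, and the 5-exo closure may be sluggish. The fallback replaces the epoxide and Lewis acid by a cyclic sulfate, a stronger electrophile that needs no activation. It sets out from 4 and comes back at 7.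
- Hydrolysis of 4 (KOH, H2O/DMSO, 70 °C) should give (2S)-3-(methoxymethoxy)-3-methylbutane-1,2-diol F1 with C2 retained.
- SOCl2/Et3N should convert it into the cyclic sulfite (4S)-4-[2-(methoxymethoxy)propan-2-yl]-1,3,2-dioxathiolane 2-oxide F2 (epimers at sulfur).
- RuCl3 (cat.)/NaIO4 should oxidise that to the cyclic sulfate (4S)-4-[2-(methoxymethoxy)propan-2-yl]-1,3,2-dioxathiolane 2,2-dioxide F3.
- Aryllithium 6 should open F3 at CH2 at −78 °C to lithium (2S)-3-(methoxymethoxy)-3-methyl-1-(2,4,6-trifluorophenyl)butan-2-yl sulfate F4.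
- Hydrolysis of the sulfate ester (cat. H2SO4, 1 equiv H2O, THF, rt) should give alcohol 7, which is closed to 8 with KOtBu as in step 4.

Step 8. The second fluoride displacement may stall once the ring has become electron-rich, because the flanked and enolisable ketone is only a moderate activator, and prolonged heating with alkoxide may erode the material. The fallback carries out the exchange on an aldehyde, which cannot enolise and activates more strongly, and builds the ketone afterwards. It sets out from 12 and comes back at 20.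
- Lithiation of 12 to 16 as in step 7 and a DMF quench should give (2S)-4,6-difluoro-2-[2-(methoxymethoxy)propan-2-yl]-5-(3-methylbut-2-en-1-yl)-2,3-dihydro-1-benzofuran-7-carbaldehyde F5.
- Allyl alcohol with Cs2CO3 in DMF at 80 °C should give (2S)-4,6-bis(allyloxy)-2-[2-(methoxymethoxy)propan-2-yl]-5-(3-methylbut-2-en-1-yl)-2,3-dihydro-1-benzofuran-7-carbaldehyde F6.
- 2-(4-Methoxyphenyl)ethylmagnesium bromide F7, made from commercial 1-(2-bromoethyl)-4-methoxybenzene and Mg, should add to F6.
- The adduct is 1-[(2S)-4,6-bis(allyloxy)-2-[2-(methoxymethoxy)propan-2-yl]-5-(3-methylbut-2-en-1-yl)-2,3-dihydro-1-benzofuran-7-yl]-3-(4-methoxyphenyl)propan-1-ol F8, an inconsequential mixture of carbinol epimers.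
- Dess–Martin periodinane should oxidise F8 to 20.

Step 7. Addition of the hindered aryllithium to the amide may be slow at the low temperature it tolerates, which leaves room for deprotonation of the amide α-CH2 or for fluoride loss on warming. The fallback uses an aldehyde, a faster electrophile at −78 °C, followed by oxidation. It sets out from 15 (with 16 generated from 12 as before) and comes back at 18.
- i-Bu2AlH (THF, −78 °C) should reduce 15 to 3-(4-methoxyphenyl)propanal F9.
- Aryllithium 16 should add to F9 to give 1-[(2S)-4,6-difluoro-2-[2-(methoxymethoxy)propan-2-yl]-5-(3-methylbut-2-en-1-yl)-2,3-dihydro-1-benzofuran-7-yl]-3-(4-methoxyphenyl)propan-1-ol F10 (epimers at the carbinol carbon).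
- Dess–Martin periodinane should oxidise F10 to 18.

Further compounds
F1 | step 4 | (2S)-3-(methoxymethoxy)-3-methylbutane-1,2-diol | COCOC(C)(C)[C@@H](O)CO
F2 | step 4 | (4S)-4-[2-(methoxymethoxy)propan-2-yl]-1,3,2-dioxathiolane 2-oxide | COCOC(C)(C)[C@@H]1COS(=O)O1
F3 | step 4 | (4S)-4-[2-(methoxymethoxy)propan-2-yl]-1,3,2-dioxathiolane 2,2-dioxide | COCOC(C)(C)[C@@H]1COS(=O)(=O)O1
F4 | step 4 | lithium (2S)-3-(methoxymethoxy)-3-methyl-1-(2,4,6-trifluorophenyl)butan-2-yl sulfate | COCOC(C)(C)[C@@H](OS(=O)(=O)[O-])Cc1c(F)cc(F)cc1F.[Li+]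
F5 | step 8 | (2S)-4,6-difluoro-2-[2-(methoxymethoxy)propan-2-yl]-5-(3-methylbut-2-en-1-yl)-2,3-dihydro-1-benzofuran-7-carbaldehyde | COCOC(C)(C)[C@@H]1Cc2c(F)c(CC=C(C)C)c(F)c(C=O)c2O1
F6 | step 8 | (2S)-4,6-bis(allyloxy)-2-[2-(methoxymethoxy)propan-2-yl]-5-(3-methylbut-2-en-1-yl)-2,3-dihydro-1-benzofuran-7-carbaldehyde | COCOC(C)(C)[C@@H]1Cc2c(OCC=C)c(CC=C(C)C)c(OCC=C)c(C=O)c2O1
F7 | step 8 | 2-(4-methoxyphenyl)ethylmagnesium bromide | COc1ccc(CC[Mg]Br)cc1
F8 | step 8 | 1-[(2S)-4,6-bis(allyloxy)-2-[2-(methoxymethoxy)propan-2-yl]-5-(3-methylbut-2-en-1-yl)-2,3-dihydro-1-benzofuran-7-yl]-3-(4-methoxyphenyl)propan-1-ol | COc1ccc(CCC(O)c2c(OCC=C)c(CC=C(C)C)c(OCC=C)c3c2O[C@H](C(C)(C)OCOC)C3)cc1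
F9 | step 7 | 3-(4-methoxyphenyl)propanal | COc1ccc(CCC=O)cc1
F10 | step 7 | 1-[(2S)-4,6-difluoro-2-[2-(methoxymethoxy)propan-2-yl]-5-(3-methylbut-2-en-1-yl)-2,3-dihydro-1-benzofuran-7-yl]-3-(4-methoxyphenyl)propan-1-ol | COc1ccc(CCC(O)c2c(F)c(CC=C(C)C)c(F)c3c2O[C@H](C(C)(C)OCOC)C3)cc1
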